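**Retrosynthetic overview**
- Ring C's C2=C3 double bond comes from dehydration of a 3-aryl-3-hydroxychroman-4-one.
- Key disconnection C3–C4: the formyl carbon of a salicylaldehyde ether, made nucleophilic as a carbene-bound acyl anion, closes onto the carbonyl carbon of a tethered aryl ketone (intramolecular crossed benzoin).
- O1–C2: Williamson ether bond between the less hindered phenol of a C-prenylated 2,6-dihydroxy-4-methoxybenzaldehyde and an α-chloro ketone; this fixes the 6-prenyl (not 8-prenyl) pattern before ring closure.
- The α-chloro ketone comes from Friedel–Crafts chloroacetylation of 1,2,4-trimethoxybenzene; the prenyl group from C-alkylation of the symmetric dihydroxybenzaldehyde.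
- Ring order: rings A and B are bought as arenes; ring C is closed last (O1–C2, then C3–C4) and then made unsaturated by loss of water.

Assumption: the target has no stereocentre, so "single enantiomer" needs no action (the one stereocentre made on the way, C3 of 8, is racemic and is erased in the last step); 2,6-dihydroxy-4-methoxybenzaldehyde is taken as a catalogue building block.

**Route**

Step 1
Reactants: 1 2,6-dihydroxy-4-methoxybenzaldehyde; 2 prenyl bromide (1-bromo-3-methylbut-2-ene)
Product: 3 2,6-dihydroxy-4-methoxy-3-(3-methylbut-2-en-1-yl)benzaldehyde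
Conditions: DBU (1.1 equiv), 2 (1.0 equiv), THF, 0 °C to rt
Reagents that add atoms: none
Why: C-alkylation of a phloroglucinol-type phenoxide (Friedel–Crafts-type C-prenylation) at the ring carbon ortho to one phenoxide oxygen and para to the other, where the two open ring positions are equivalent by symmetry so only one mono-C-prenyl isomer can form (O-prenyl and di-prenyl by-products are removed by chromatography).

Step 2
Reactants: 4 1,2,4-trimethoxybenzene; 5 chloroacetyl chloride
Product: 6 2-chloro-1-(2,4,5-trimethoxyphenyl)ethan-1-one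
Conditions: AlCl3 (1.1 equiv), CH2Cl2, −10 to 0 °C, 1 h; ice/dilute HCl quench
Reagents that add atoms: none
Why: Friedel–Crafts acylation at C5 of 4, the only position activated by two methoxy groups (ortho to one, para to another), kept cold and short so that AlCl3 does not cleave the methoxy group ortho to the new ketone.

Step 3
Reactants: 3 2,6-dihydroxy-4-methoxy-3-(3-methylbut-2-en-1-yl)benzaldehyde; 6 2-chloro-1-(2,4,5-trimethoxyphenyl)ethan-1-one
Product: 7 2-hydroxy-4-methoxy-3-(3-methylbut-2-en-1-yl)-6-[2-oxo-2-(2,4,5-trimethoxyphenyl)ethoxy]benzaldehyde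
Conditions: K2CO3 (1.1 equiv), 6 (1.0 equiv), DMF, rt
Reagents that add atoms: none
Why: Williamson ether synthesis in which the C6–OH (flanked by H) reacts because the C2–OH is held in the hydrogen bond to the formyl oxygen by the neighbouring prenyl group, the remaining OH is then chelated and inert to a second alkylation, and room temperature avoids aldol closure of the product to a 2-aroylbenzofuran (Rap–Stoermer).

Step 4
Reactants: 7 2-hydroxy-4-methoxy-3-(3-methylbut-2-en-1-yl)-6-[2-oxo-2-(2,4,5-trimethoxyphenyl)ethoxy]benzaldehyde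
Product: 8 3,5-dihydroxy-7-methoxy-6-(3-methylbut-2-en-1-yl)-3-(2,4,5-trimethoxyphenyl)-2,3-dihydro-4H-chromen-4-one (racemic)
Conditions: 2-(pentafluorophenyl)-6,7-dihydro-5H-pyrrolo[2,1-c][1,2,4]triazol-2-ium tetrafluoroborate (20 mol %), Et3N (1.0 equiv), PhMe, 40 °C, argon
Reagents that add atoms: none
Why: N-heterocyclic-carbene-catalysed intramolecular crossed aldehyde–ketone benzoin reaction, in which the carbene turns the formyl carbon into a nucleophilic acyl anion equivalent that attacks the tethered ketone carbon in a six-membered ring closure (known for 2-(2-oxoalkoxy)benzaldehydes giving 3-hydroxychroman-4-ones), the new C3 stereocentre being formed racemic with the achiral catalyst and removed in step 5.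

Step 5
Reactants: 8 3,5-dihydroxy-7-methoxy-6-(3-methylbut-2-en-1-yl)-3-(2,4,5-trimethoxyphenyl)-2,3-dihydro-4H-chromen-4-one
Product: 10 5-hydroxy-7-methoxy-6-(3-methylbut-2-en-1-yl)-3-(2,4,5-trimethoxyphenyl)-4H-chromen-4-one, via chlorosulfite ester 9 (not isolated)
Conditions: SOCl2 (1.5 equiv), pyridine (5 equiv), CH2Cl2, 0 °C to rt
Reagents that add atoms: none
Why: Dehydration of a tertiary benzylic alcohol through its chlorosulfite (SOCl2/pyridine elimination), where ionisation at C3 is helped by the electron-rich trimethoxyphenyl group and loss of a C2 proton gives the conjugated 4-pyranone, while the pyridine buffer keeps acid away from the ortho-prenylphenol and the chelated 5-OH is not acylated.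

**Compound list**
1 | 2,6-dihydroxy-4-methoxybenzaldehyde | COc1cc(O)c(C=O)c(O)c1 | starting material
2 | prenyl bromide (1-bromo-3-methylbut-2-ene) | CC(C)=CCBr | starting material
3 | 2,6-dihydroxy-4-methoxy-3-(3-methylbut-2-en-1-yl)benzaldehyde | COc1cc(O)c(C=O)c(O)c1CC=C(C)C | intermediate
4 | 1,2,4-trimethoxybenzene | COc1ccc(OC)c(OC)c1 | starting material
5 | chloroacetyl chloride | ClCC(Cl)=O | starting material
6 | 2-chloro-1-(2,4,5-trimethoxyphenyl)ethan-1-one | COc1cc(OC)c(C(=O)CCl)cc1OC | intermediate
7 | 2-hydroxy-4-methoxy-3-(3-methylbut-2-en-1-yl)-6-[2-oxo-2-(2,4,5-trimethoxyphenyl)ethoxy]benzaldehyde | COc1cc(OCC(=O)c2cc(OC)c(OC)cc2OC)c(C=O)c(O)c1CC=C(C)C | intermediate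
8 | 3,5-dihydroxy-7-methoxy-6-(3-methylbut-2-en-1-yl)-3-(2,4,5-trimethoxyphenyl)-2,3-dihydro-4H-chromen-4-one (racemic) | COc1cc2OCC(O)(c3cc(OC)c(OC)cc3OC)C(=O)c2c(O)c1CC=C(C)C | intermediate
9 | chlorosulfite ester of 8 at the C3 oxygen (not isolated) | COc1cc2OCC(OS(=O)Cl)(c3cc(OC)c(OC)cc3OC)C(=O)c2c(O)c1CC=C(C)C | intermediate
10 | 5-hydroxy-7-methoxy-6-(3-methylbut-2-en-1-yl)-3-(2,4,5-trimethoxyphenyl)-4H-chromen-4-one (achiral) | COc1cc(OC)c(-c2coc3cc(OC)c(CC=C(C)C)c(O)c3c2=O)cc1OC | target

**Step count**
Total steps: 5. Longest linear sequence: 4 steps (1 → 3 → 7 → 8 → 10); step 2 is a one-step side branch.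

**Three steps most likely to fail, with fallbacks**

Step 4 (carbene-catalysed benzoin closure). The aldehyde is di-ortho-substituted, electron-rich and chelated by the free phenol, and the acceptor is an electron-rich, ortho-substituted aryl ketone; carbene addition or the ring closure may be slow, and base can divert 7 to the benzofuran. The fallback sets out from 7 and replaces acyl-anion catalysis by a reductive carbonyl–carbonyl coupling. Treatment with SmI2 (2.5 equiv) in THF/t-BuOH at −78 °C joins the aldehyde and ketone carbons in a pinacol cyclisation to give rac-cis-7-methoxy-6-(3-methylbut-2-en-1-yl)-3-(2,4,5-trimethoxyphenyl)-3,4-dihydro-2H-chromene-3,4,5-triol F5; the low temperature is there so that ring closure outruns loss of aryloxide from the ketone-derived ketyl. MnO2 in CH2Cl2 at rt then oxidises only the secondary benzylic C4 carbinol, and the route is rejoined at 8.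

Step 3 (which phenol is alkylated). If the steric and chelation bias gives a mixture of ethers, the regiochemistry is fixed by order instead of by selectivity. The fallback sets out from 1 and 6. The symmetric diol 1 is alkylated with 6 (K2CO3, DMF, rt), where no regiochemical question exists, to give 2-hydroxy-4-methoxy-6-[2-oxo-2-(2,4,5-trimethoxyphenyl)ethoxy]benzaldehyde F3. The remaining chelated OH is converted into its 1,1-dimethylallyl ether with tert-butyl 2-methylbut-3-en-2-yl carbonate and Pd(PPh3)4 (THF, rt) to give 4-methoxy-2-[(2-methylbut-3-en-2-yl)oxy]-6-[2-oxo-2-(2,4,5-trimethoxyphenyl)ethoxy]benzaldehyde F4. Heating in PhMe at 100 °C brings about an aromatic Claisen rearrangement to the only free ortho carbon, which puts the prenyl group next to the liberated OH and comes back to the route at 7.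

Step 1 (direct C-prenylation). Yields of phenoxide C-prenylation are often modest because of O-alkylation and double alkylation. The fallback sets out from 1 and delivers the side chain by a sigmatropic shift. Mono-O-allylation (allyl bromide, K2CO3, acetone, rt) gives 2-(allyloxy)-6-hydroxy-4-methoxybenzaldehyde F1. Claisen rearrangement (N,N-diethylaniline, 190 °C) moves the allyl group to the only free ortho carbon and gives 3-allyl-2,6-dihydroxy-4-methoxybenzaldehyde F2. Cross-metathesis with excess 2-methylbut-2-ene (second-generation Grubbs catalyst, (H2IMes)(PCy3)Cl2Ru=CHPh, CH2Cl2, 40 °C) turns allyl into prenyl and comes back to the route at 3.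

**Further compounds**
F1 | step 1 | 2-(allyloxy)-6-hydroxy-4-methoxybenzaldehyde | COc1cc(O)c(C=O)c(OCC=C)c1
F2 | step 1 | 3-allyl-2,6-dihydroxy-4-methoxybenzaldehyde | COc1cc(O)c(C=O)c(O)c1CC=C
F3 | step 3 | 2-hydroxy-4-methoxy-6-[2-oxo-2-(2,4,5-trimethoxyphenyl)ethoxy]benzaldehyde | COc1cc(O)c(C=O)c(OCC(=O)c2cc(OC)c(OC)cc2OC)c1
F4 | step 3 | 4-methoxy-2-[(2-methylbut-3-en-2-yl)oxy]-6-[2-oxo-2-(2,4,5-trimethoxyphenyl)ethoxy]benzaldehyde | COc1cc(OC(C)(C)C=C)c(C=O)c(OCC(=O)c2cc(OC)c(OC)cc2OC)c1
F5 | step 4 | rac-cis-7-methoxy-6-(3-methylbut-2-en-1-yl)-3-(2,4,5-trimethoxyphenyl)-3,4-dihydro-2H-chromene-3,4,5-triol (one enantiomer drawn) | COc1cc2OC[C@@](O)(c3cc(OC)c(OC)cc3OC)[C@H](O)c2c(O)c1CC=C(C)C
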